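## Analysis of the target

The target is a single oxolane ring (O1, C2, C3, C4, C5) that carries 3,4-dihydroxyphenyl groups on C2 and C5 and acetoxymethyl arms on C3 (through C6) and C4 (through C7), so all four ring carbons are stereocentres. Both aryl groups lie on one face and both arms on the other: 2,5-cis, 3,4-cis, 2,3-trans and 4,5-trans. A mirror plane through O1 and the midpoint of C3–C4 makes the compound meso, (2R,3S,4R,5S), so only relative configuration has to be controlled. The sensitive groups are the two catechols (air oxidation, so they stay masked to the end), the two primary acetates (lost to base or hydride, so they go on late) and the C2–O1 and C5–O1 bonds, which are benzylic ethers of para-oxygenated arenes and can ionise under acid or be cut by hydrogenolysis. The difficulty is stereochemical: four contiguous centres on a flexible five-membered ring, with the two arms eclipsed cis to each other, an arrangement that equilibration alone does not deliver. The strategy rests on the pattern around the ring: C5 is an aryl carbinol carbon, C2 is an aryl carbon at the aldehyde oxidation level, and C4 carries a one-carbon arm (C7) that can be an aldehyde, which is the pattern left when an oxocarbenium–alkene cyclisation is terminated by a pinacol shift. Because C6 on C3 must be cis to C7, a five-membered lactol between them can be used to police C4.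

## Retrosynthetic reasoning

**15 to 14.** The four phenolic O–benzyl bonds are cut last. Benzyl ethers survive Lewis acid, carbonate base and hydride, and they leave under neutral conditions that do not touch the acetates.

**14 to 13.** The two ester C–O bonds are cut next, so that the acetates appear only after all basic and reducing steps. Diol 13 is meso, so the two hydroxyls are equivalent and need no differentiation.

**13 to 12.** The C7–O bond of a lactol is the next retron: 13 is the reduction product of the cis-fused bicyclic lactol 12, in which C7 is bonded to the oxygen on C6. The bicycle can only be cis-fused, so in 12 the 3,4-cis relationship is structural.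

**12 to 9.** Lactol 12 is traced to aldehyde 9, its C4 epimer with C6 still acetylated. The forward step has to remove the acetate (giving 10), invert C4 through the enolate (giving 11) and trap 11 as the lactol. Only 11 can close the ring, so the equilibrium drains to 12.

**9 to 7 and 1 (key disconnection).** The C4–C5 bond is undone as a pinacol shift, with C5 returned to the carbon that is now C7, and then C2–C3 and O1–C2 are cut. This gives the allylic diol 7 and aldehyde 1, which pass through acetal 8 in the forward direction. The cut is made here because it divides the ring into two pieces of similar size, both derived from the same aldehyde 1, and because the forward reaction forms three bonds and sets C2, C3 and C5 in one chair-organised event. The forward reaction must cyclise 6-endo and contract the ring rather than shift hydride.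

**7 to 6.** The O–CH2OMe bond is cut. The methoxymethyl group is the price of the syn-selective construction of the diol and has to come off without ionising the electron-rich benzylic alcohol.

**6 to 4 and 5.** The E double bond between the future C3 and C4 is cut by cross-metathesis logic. The vinyl group of 4 supplies the future C4, and diacetate 5 supplies C3 and C6 already carrying the acetate. The forward step must give the E isomer, since the alkene geometry is relayed to C3.

**4 to 1 and 2.** The bond between the two carbinol carbons (future C5 and C7) is cut. Allyl ether 2, metalated and transferred to boron as reagent 3, adds to aldehyde 1 and sets the syn relationship of the two oxygen-bearing carbons; the benzylic oxygen introduced here is the one that later carries the oxocarbenium ion.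

## Alternatives that were turned down

Alternative 1: Templated [2+2] photodimerisation of two cinnamate units. On paper the ring oxygen is lifted out and C2 is joined directly to C5, so the four ring carbons become a cyclobutane, which is then cut at C3–C4 and C2–C5 into two cinnamate halves. In the forward direction, irradiation of bis-cinnamate A1, whose two alkenes are held parallel on a naphthalene-1,8-diyl template, should give the β-truxinate A2 by intramolecular [2+2] photocycloaddition; later the template is removed, the C2–C5 bond is cleaved oxidatively and bridged by oxygen, and the esters are reduced. In its favour, it uses the mirror symmetry from the first step, both arms are at the same oxidation level, and 3,4-cis, 2,3-trans and 4,5-trans are all present in A2. Against it, exchanging the C2–C5 σ bond for a C–O–C bridge needs one-electron oxidation of an electron-rich 1,2-diarylcyclobutane, then fragmentation and re-closure through benzylic cations or radicals; at that point C2 and C5 are planar and A2 no longer controls their configuration. Four benzyloxy groups must also survive the oxidant, and putting on and taking off the template costs steps. This route is stronger on symmetry and on securing 3,4-cis without epimerisation. The chosen route instead fixes C2, C3 and C5 in one bond-forming event and corrects the one wrong centre thermodynamically, at a similar length.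

Alternative 2: Syn bis-methoxycarbonylation of a preformed dihydrofuran. Both exocyclic bonds C3–C6 and C4–C7 are cut, leaving the cis-2,5-diaryl-2,5-dihydrofuran A3. In the forward direction, carbon monoxide and methanol under Pd(OCOCF3)2, an aryl α-diimine ligand and benzoquinone should add two methoxycarbonyl groups syn across C3=C4 from the face opposite the aryls, giving diester A4. In its favour, all four centres come out right in one step, nothing needs epimerising, and A4 is three steps from the target; on stereochemical economy after the key step it beats the chosen route. Against it, no ring is formed, so A3 must be made first and as the cis isomer. A3 is a doubly allylic, doubly benzylic ether that needs to lose only two hydrogens to become aromatic, and divalent palladium with benzoquinone is the kind of system that brings about that dehydrogenation. After the first carbopalladation the metal sits on the same face as the C5 hydrogen, so β-hydride elimination competes with the second carbon monoxide insertion. The chosen route builds the ring and three centres together from two simple fragments by non-oxidative cationic chemistry, and pays with one corrective epimerisation.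

Alternative 3: Annulation of aldehyde 1 with a lactone-fused donor–acceptor cyclopropane. C5–O1 and C2–C3 are cut, a formal [3+2] between aldehyde 1 and cyclopropane A6, whose lactone already joins C6 to C7. Under Sn(OTf)2 the aldehyde oxygen should open the cyclopropane at its benzylic carbon and the enolate should close on the oxocarbenium carbon, giving bicycle A7. In its favour, it is convergent, 2,5-cis is the normal outcome of this annulation, and the lactone makes 3,4-cis structural from the start, which is stronger than enforcing it afterwards. Against it, the opening is stereospecific with inversion at the benzylic carbon. Cyclopropane A5, the isomer an E-alkene delivers (aryl trans to the lactone methylene), would therefore place the C5 aryl cis to C7, the wrong relationship. The target needs A6, with the aryl on the concave face, which is harder to make and harder for the aldehyde to approach. With a 3,4-dialkoxyphenyl donor the cyclopropane can also ionise to an open benzylic cation, and then stereospecificity is lost. The extra ester on the quaternary carbon of A7 must be removed afterwards, and the cyclopropane needs diazo chemistry. The chosen route reaches its precursor in three steps from commercial materials and sets C5 relative to C2 and C3 in a chair instead of relying on inversion at a labile benzylic carbon.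

Key step: step 4

**Remarks on the chemistry.**
- The target is meso. The chiral intermediates are drawn as the enantiomer expected from (+)-Ipc2BOMe, but the antipode or the racemate would serve equally, and all stereochemical statements concern relative configuration.
- Ring-containing intermediates use the locants of the target: C2 is the ring carbon from the second molecule of 1, C5 the former benzylic carbinol carbon, C6 the arm on C3 and C7 the arm on C4.

## Route

Step 1
Reactants: 1 3,4-bis(benzyloxy)benzaldehyde; 2 3-(methoxymethoxy)prop-1-ene
Product: 4 (1S,2S)-1-[3,4-bis(benzyloxy)phenyl]-2-(methoxymethoxy)but-3-en-1-ol (syn), via Z-alkoxyallylborane 3 (not isolated)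
Conditions: s-BuLi, THF, −78 °C; (+)-Ipc2BOMe; BF3·OEt2; then 1, −78 °C → rt; NaOH, H2O2
Reagents that add atoms: none
Why: γ-Alkoxyallylboration: lithiated 2 is transferred to boron as the Z-γ-alkoxyallylborane 3, which adds to the aldehyde through a closed chair transition state, so the Z geometry becomes the syn relationship of the two new carbinol centres. The isopinocampheyl groups choose the aldehyde face, which is immaterial for the meso target.

Step 2
Reactants: 4 (1S,2S)-1-[3,4-bis(benzyloxy)phenyl]-2-(methoxymethoxy)but-3-en-1-ol; 5 (Z)-but-2-ene-1,4-diyl diacetate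
Product: 6 (2E,4S,5S)-5-[3,4-bis(benzyloxy)phenyl]-5-hydroxy-4-(methoxymethoxy)pent-2-en-1-yl acetate
Conditions: 5 (3 equiv), (H2IMes)(PCy3)Cl2Ru=CHPh (second-generation Grubbs catalyst, 5 mol %), CH2Cl2, 40 °C
Reagents that add atoms: none
Why: Olefin cross-metathesis: the vinyl group, hindered by its allylic oxygen, homodimerises slowly and is capped by the excess symmetrical diacetate, and the reversible process should settle on the E alkene. The free alcohol, acetal and benzyl ethers are tolerated; any Z isomer is removed by chromatography because the alkene geometry is later relayed to C3.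

Step 3
Reactants: 6 (2E,4S,5S)-5-[3,4-bis(benzyloxy)phenyl]-5-hydroxy-4-(methoxymethoxy)pent-2-en-1-yl acetate
Product: 7 (2E,4S,5S)-5-[3,4-bis(benzyloxy)phenyl]-4,5-dihydroxypent-2-en-1-yl acetate (syn diol)
Conditions: TMSOTf (3 equiv), 2,2′-bipyridyl (4 equiv), CH2Cl2, 0 °C → rt; then H2O, rt; aq. NaHCO3
Reagents that add atoms: none
Why: Silyl triflate–bipyridyl cleavage of a methoxymethyl ether: the acetal is ionised and trapped as an N-(alkoxymethyl)pyridinium salt that water hydrolyses, while the benzylic hydroxyl is masked in situ as its trimethylsilyl ether and so can neither ionise nor close a methylene acetal. The buffered, non-protic conditions spare the allylic acetate, the benzyl ethers and both stereocentres.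

Step 4
Reactants: 7 (2E,4S,5S)-5-[3,4-bis(benzyloxy)phenyl]-4,5-dihydroxypent-2-en-1-yl acetate; 1 3,4-bis(benzyloxy)benzaldehyde
Product: 9 {(2S,3R,4S,5R)-2,5-bis[3,4-bis(benzyloxy)phenyl]-4-formyloxolan-3-yl}methyl acetate (aryls cis; formyl cis to both aryls; acetoxymethyl trans to them), via dioxolane acetal 8 (not isolated)
Conditions: 1 (1.1 equiv), PPTS (cat.), MgSO4, CH2Cl2, rt; filter; then SnCl4 (2 equiv), CH2Cl2, −78 → −20 °C; aq. NaHCO3
Reagents that add atoms: none
Why: Diol and aldehyde condense to acetal 8 (O1–C2), and SnCl4 ionises either acetal C–O bond reversibly, but only the oxocarbenium ion on the benzylic oxygen has an alkene within reach, the other mode requiring a 5-endo closure. That ion closes a six-membered ring by a 6-endo-trig Prins cyclisation through a chair (C2–C3), and the positive charge developing at C4 next to the tin alkoxide is quenched by a 1,2-shift of C5 (C4–C5), which contracts the oxane to the oxolane and releases C7 as the aldehyde; the closest known reaction type is the Prins–pinacol synthesis of 3-acyltetrahydrofurans from allylic diol acetals. C2 is set by the E-oxocarbenium ion, which places its aryl equatorial, and C5, carried over from 7, also sits with its aryl equatorial, so the aryls end 2,5-cis. C3 is set by the E alkene, which places the acetoxymethyl group equatorial and trans to the C2 aryl. C4 is set by the suprafacial shift: C5 bonds to the face of the cation it already occupies, leaving the formyl group cis to the C5 aryl and trans to C6. The step needs endo rather than 5-exo closure, which the chair and the pinacol assistance available only to the endocyclic cation should secure. It also needs ring contraction rather than hydride shift, which the syn diol should secure because its alkoxide is axial in the chair, so the carbinol C–H is equatorial and lies close to the nodal plane of the cation while the ring bond to C5 is the σ bond best placed to migrate. Low temperature should keep the benzylic C–O bonds of the product from ionising.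

Step 5
Reactants: 9 {(2S,3R,4S,5R)-2,5-bis[3,4-bis(benzyloxy)phenyl]-4-formyloxolan-3-yl}methyl acetate
Product: 12 4,6-bis[3,4-bis(benzyloxy)phenyl]tetrahydro-1H,3H-furo[3,4-c]furan-1-ol (cis-fused; aryls cis on the convex face; both anomers), via hydroxy aldehyde 10 (not isolated), via epimeric hydroxy aldehyde 11 (not isolated)
Conditions: K2CO3 (0.3 equiv), MeOH, rt
Reagents that add atoms: none
Why: Base-catalysed methanolysis frees the C6 hydroxyl (10), and the aldehyde α-centre C4 equilibrates through its enolate. Only epimer 11, with C7 cis to C6, can close the five-membered lactol of a cis-fused bicycle, so lactolisation withdraws it and funnels the material to 12 with both aryls on the convex face.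

Step 6
Reactants: 12 4,6-bis[3,4-bis(benzyloxy)phenyl]tetrahydro-1H,3H-furo[3,4-c]furan-1-ol
Product: 13 meso-{(2R,3S,4R,5S)-2,5-bis[3,4-bis(benzyloxy)phenyl]oxolane-3,4-diyl}dimethanol
Conditions: NaBH4, MeOH–THF, 0 °C
Reagents that add atoms: none
Why: Hydride reduction of a lactol, which reacts through the small equilibrium share of its ring-opened tautomer (the same hydroxy aldehyde as 11 of step 5); reduction of that carbonyl should be much faster than its enolisation, so the corrected C4 configuration is kept and the two arms become equivalent.

Step 7
Reactants: 13 meso-{(2R,3S,4R,5S)-2,5-bis[3,4-bis(benzyloxy)phenyl]oxolane-3,4-diyl}dimethanol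
Product: 14 meso-{(2R,3S,4R,5S)-2,5-bis[3,4-bis(benzyloxy)phenyl]oxolane-3,4-diyl}bis(methylene) diacetate
Conditions: Ac2O, pyridine, DMAP (cat.), CH2Cl2, rt
Reagents that add atoms: acetic anhydride, CC(=O)OC(C)=O
Why: DMAP-catalysed acylation of two unhindered primary alcohols; no stereocentre is involved and the phenols are still protected, so only the arms are acetylated.

Step 8
Reactants: 14 meso-{(2R,3S,4R,5S)-2,5-bis[3,4-bis(benzyloxy)phenyl]oxolane-3,4-diyl}bis(methylene) diacetate
Product: 15 meso-[(2R,3S,4R,5S)-2,5-bis(3,4-dihydroxyphenyl)oxolane-3,4-diyl]bis(methylene) diacetate (target)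
Conditions: H2 (1 atm), 10% Pd/C, EtOAc, rt
Reagents that add atoms: none
Why: Catalytic hydrogenolysis of four aryl benzyl ethers, which should be cleaved well before the secondary benzylic C–O bonds of the ring if the reaction is stopped after uptake of four equivalents. The neutral conditions leave the acetates in place and do not promote acyl transfer to the phenols.

## Compound list

1 | 3,4-bis(benzyloxy)benzaldehyde | O=Cc1ccc(OCc2ccccc2)c(OCc2ccccc2)c1 | starting material
2 | 3-(methoxymethoxy)prop-1-ene | C=CCOCOC | starting material
3 | [(Z)-3-(methoxymethoxy)prop-2-en-1-yl]diisopinocampheylborane (from (+)-Ipc2BOMe) | COCO/C=C\CB([C@H]1C[C@H]2C[C@@H]([C@@H]1C)C2(C)C)[C@H]1C[C@H]2C[C@@H]([C@@H]1C)C2(C)C | intermediate (not isolated)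
4 | (1S,2S)-1-[3,4-bis(benzyloxy)phenyl]-2-(methoxymethoxy)but-3-en-1-ol | O[C@H]([C@@H](OCOC)C=C)c1ccc(OCc2ccccc2)c(OCc2ccccc2)c1 | intermediate
5 | (Z)-but-2-ene-1,4-diyl diacetate | CC(=O)OC/C=C\COC(C)=O | starting material
6 | (2E,4S,5S)-5-[3,4-bis(benzyloxy)phenyl]-5-hydroxy-4-(methoxymethoxy)pent-2-en-1-yl acetate | O[C@H]([C@@H](OCOC)/C=C/COC(C)=O)c1ccc(OCc2ccccc2)c(OCc2ccccc2)c1 | intermediate
7 | (2E,4S,5S)-5-[3,4-bis(benzyloxy)phenyl]-4,5-dihydroxypent-2-en-1-yl acetate (syn diol) | O[C@H]([C@@H](O)/C=C/COC(C)=O)c1ccc(OCc2ccccc2)c(OCc2ccccc2)c1 | intermediate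
8 | (E)-3-{(4S,5S)-2,5-bis[3,4-bis(benzyloxy)phenyl]-1,3-dioxolan-4-yl}prop-2-en-1-yl acetate (4,5-trans; both epimers at the acetal carbon) | CC(=O)OC/C=C/[C@@H]1OC(c2ccc(OCc3ccccc3)c(OCc3ccccc3)c2)O[C@H]1c1ccc(OCc2ccccc2)c(OCc2ccccc2)c1 | intermediate (not isolated)
9 | {(2S,3R,4S,5R)-2,5-bis[3,4-bis(benzyloxy)phenyl]-4-formyloxolan-3-yl}methyl acetate (aryls cis; formyl cis to both aryls; acetoxymethyl trans to them) | O=C[C@H]1[C@H](COC(C)=O)[C@@H](c2ccc(OCc3ccccc3)c(OCc3ccccc3)c2)O[C@H]1c1ccc(OCc2ccccc2)c(OCc2ccccc2)c1 | intermediate
10 | 2,5-bis[3,4-bis(benzyloxy)phenyl]-4-(hydroxymethyl)oxolane-3-carbaldehyde (formyl cis to the aryls, trans to the hydroxymethyl group) | O=C[C@H]1[C@H](CO)[C@@H](c2ccc(OCc3ccccc3)c(OCc3ccccc3)c2)O[C@H]1c1ccc(OCc2ccccc2)c(OCc2ccccc2)c1 | intermediate (not isolated)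
11 | 2,5-bis[3,4-bis(benzyloxy)phenyl]-4-(hydroxymethyl)oxolane-3-carbaldehyde (formyl cis to the hydroxymethyl group, trans to the aryls) | O=C[C@@H]1[C@H](CO)[C@@H](c2ccc(OCc3ccccc3)c(OCc3ccccc3)c2)O[C@H]1c1ccc(OCc2ccccc2)c(OCc2ccccc2)c1 | intermediate (not isolated)
12 | 4,6-bis[3,4-bis(benzyloxy)phenyl]tetrahydro-1H,3H-furo[3,4-c]furan-1-ol (cis-fused; aryls cis, on the convex face; both anomers) | OC1OC[C@@H]2[C@@H](c3ccc(OCc4ccccc4)c(OCc4ccccc4)c3)O[C@@H](c3ccc(OCc4ccccc4)c(OCc4ccccc4)c3)[C@H]12 | intermediate
13 | meso-{(2R,3S,4R,5S)-2,5-bis[3,4-bis(benzyloxy)phenyl]oxolane-3,4-diyl}dimethanol | OC[C@@H]1[C@H](CO)[C@@H](c2ccc(OCc3ccccc3)c(OCc3ccccc3)c2)O[C@H]1c1ccc(OCc2ccccc2)c(OCc2ccccc2)c1 | intermediate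
14 | meso-{(2R,3S,4R,5S)-2,5-bis[3,4-bis(benzyloxy)phenyl]oxolane-3,4-diyl}bis(methylene) diacetate | CC(=O)OC[C@@H]1[C@H](COC(C)=O)[C@@H](c2ccc(OCc3ccccc3)c(OCc3ccccc3)c2)O[C@H]1c1ccc(OCc2ccccc2)c(OCc2ccccc2)c1 | intermediate
15 | meso-[(2R,3S,4R,5S)-2,5-bis(3,4-dihydroxyphenyl)oxolane-3,4-diyl]bis(methylene) diacetate | CC(=O)OC[C@@H]1[C@H](COC(C)=O)[C@@H](c2ccc(O)c(O)c2)O[C@H]1c1ccc(O)c(O)c1 | target

## Step count and least certain steps

Total step count: 8. Longest linear sequence: 8 steps (1 → 4 → 6 → 7 → 9 → 12 → 13 → 14 → 15).

**Step 4 (key step).** The alkene is 1,2-disubstituted, so the Prins closure can only lead to a secondary cation and depends on the pinacol shift taking part as the bond forms. It also carries an allylic acetate, which lowers its nucleophilicity and offers its carbonyl oxygen to a cation at the other alkene carbon. The closure may therefore be slow, or may go 5-exo with acetate participation instead of 6-endo with the pinacol shift. A second risk is erosion of configuration, by ionisation of the electron-rich benzylic C–O bonds or by a competing oxonia-Cope/aldol pathway in which C5 becomes planar for a time. The fallback sets out from 4 and replaces the acetate by a silyl ether that neither withdraws as strongly nor participates. Cross-metathesis of 4 with (Z)-1,4-bis[(tert-butyldiphenylsilyl)oxy]but-2-ene F1 (from (Z)-but-2-ene-1,4-diol, TBDPSCl and imidazole) would give the silyl ether F2. Cleavage of the methoxymethyl group as in step 3 would give diol F3. Condensation with 1 and SnCl4 as in step 4 would give the silyloxymethyl aldehyde F4. TBAF buffered with AcOH would then free the hydroxyl and return the material to the route at 10, which goes on to 12 under the conditions of step 5.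

**Step 3.** The methoxymethyl-derived oxocarbenium ion may be captured by the neighbouring hydroxyl to give a cyclic methylene acetal, or the benzylic C–O bond may ionise under the silyl triflate, with substitution or elimination. The fallback sets out from 1 and avoids any acid-labile acetal on the diol. Addition of (Z)-tributyl{3-[(tert-butyldimethylsilyl)oxy]prop-2-en-1-yl}stannane F5 (from allyl tert-butyldimethylsilyl ether, s-BuLi and Bu3SnCl) to 1 with BF3·OEt2 at −78 °C should give the syn hydroxy silyl ether F6 through an open transition state. F6 is racemic, which is sufficient. Cross-metathesis with 5 as in step 2 would give the silyl-protected allylic acetate F7, and TBAF buffered with AcOH would return to the route at 7.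

**Step 5.** Funnelling may be incomplete if the lactol does not pull the epimerisation far enough, and the enolisable aldehyde may undergo side reactions under base (self-aldol condensation, or β-elimination of the ring oxygen with opening of the oxolane). The fallback sets out from 9 and moves the correction to the ester oxidation level, where ring closure is an irreversible sink. Pinnick oxidation (NaClO2, NaH2PO4, 2-methylbut-2-ene) would give acid F8, and TMSCHN2 in MeOH–toluene the methyl ester F9. NaOMe in MeOH would then remove the acetate, epimerise C4 and close the cis-fused lactone F10. LiAlH4 in THF reduces F10 and returns to the route at 13.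

**Step 8.** Over-reduction is possible, that is hydrogenolysis of the ring C2–O1 and C5–O1 bonds, which become more labile once the para-hydroxyl groups are free. The fallback sets out from 14 and returns at 15 without a new intermediate. The benzyl groups are removed by Lewis-acid debenzylation with BCl3 and pentamethylbenzene as cation scavenger in CH2Cl2 at −78 °C, which tolerates the acetates.

## Further compounds

F1 | step 4 | (Z)-1,4-bis[(tert-butyldiphenylsilyl)oxy]but-2-ene | CC(C)(C)[Si](c1ccccc1)(c1ccccc1)OC/C=C\CO[Si](c1ccccc1)(c1ccccc1)C(C)(C)C
F2 | step 4 | (1S,2S,3E)-1-[3,4-bis(benzyloxy)phenyl]-5-[(tert-butyldiphenylsilyl)oxy]-2-(methoxymethoxy)pent-3-en-1-ol | O[C@H]([C@@H](OCOC)/C=C/CO[Si](c1ccccc1)(c1ccccc1)C(C)(C)C)c1ccc(OCc2ccccc2)c(OCc2ccccc2)c1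
F3 | step 4 | (1S,2S,3E)-1-[3,4-bis(benzyloxy)phenyl]-5-[(tert-butyldiphenylsilyl)oxy]pent-3-ene-1,2-diol | O[C@H]([C@@H](O)/C=C/CO[Si](c1ccccc1)(c1ccccc1)C(C)(C)C)c1ccc(OCc2ccccc2)c(OCc2ccccc2)c1
F4 | step 4 | 2,5-bis[3,4-bis(benzyloxy)phenyl]-4-{[(tert-butyldiphenylsilyl)oxy]methyl}oxolane-3-carbaldehyde (aryls cis; formyl cis to both aryls; silyloxymethyl trans to them) | O=C[C@H]1[C@H](CO[Si](c2ccccc2)(c2ccccc2)C(C)(C)C)[C@@H](c2ccc(OCc3ccccc3)c(OCc3ccccc3)c2)O[C@H]1c1ccc(OCc2ccccc2)c(OCc2ccccc2)c1
F5 | step 3 | (Z)-tributyl{3-[(tert-butyldimethylsilyl)oxy]prop-2-en-1-yl}stannane | CCCC[Sn](CCCC)(CCCC)C/C=C\O[Si](C)(C)C(C)(C)C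
F6 | step 3 | syn-1-[3,4-bis(benzyloxy)phenyl]-2-[(tert-butyldimethylsilyl)oxy]but-3-en-1-ol (racemate; (1S,2S) enantiomer drawn) | O[C@H]([C@@H](O[Si](C)(C)C(C)(C)C)C=C)c1ccc(OCc2ccccc2)c(OCc2ccccc2)c1
F7 | step 3 | (E)-syn-5-[3,4-bis(benzyloxy)phenyl]-4-[(tert-butyldimethylsilyl)oxy]-5-hydroxypent-2-en-1-yl acetate (racemate; (4S,5S) enantiomer drawn) | O[C@H]([C@@H](O[Si](C)(C)C(C)(C)C)/C=C/COC(C)=O)c1ccc(OCc2ccccc2)c(OCc2ccccc2)c1
F8 | step 5 | 4-(acetoxymethyl)-2,5-bis[3,4-bis(benzyloxy)phenyl]oxolane-3-carboxylic acid (aryls cis; carboxyl cis to both aryls) | OC(=O)[C@H]1[C@H](COC(C)=O)[C@@H](c2ccc(OCc3ccccc3)c(OCc3ccccc3)c2)O[C@H]1c1ccc(OCc2ccccc2)c(OCc2ccccc2)c1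
F9 | step 5 | methyl 4-(acetoxymethyl)-2,5-bis[3,4-bis(benzyloxy)phenyl]oxolane-3-carboxylate (aryls cis; ester cis to both aryls) | COC(=O)[C@H]1[C@H](COC(C)=O)[C@@H](c2ccc(OCc3ccccc3)c(OCc3ccccc3)c2)O[C@H]1c1ccc(OCc2ccccc2)c(OCc2ccccc2)c1
F10 | step 5 | 4,6-bis[3,4-bis(benzyloxy)phenyl]tetrahydro-1H,3H-furo[3,4-c]furan-1-one (cis-fused; aryls cis, on the convex face) | O=C1OC[C@@H]2[C@@H](c3ccc(OCc4ccccc4)c(OCc4ccccc4)c3)O[C@@H](c3ccc(OCc4ccccc4)c(OCc4ccccc4)c3)[C@H]12
F0 | step 8 | none | none
A1 | alternative 1 | naphthalene-1,8-diyl bis[(E)-3-(3,4-bis(benzyloxy)phenyl)prop-2-enoate] | O=C(/C=C/c1ccc(OCc2ccccc2)c(OCc2ccccc2)c1)Oc1cccc2cccc(OC(=O)/C=C/c3ccc(OCc4ccccc4)c(OCc4ccccc4)c3)c12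
A2 | alternative 1 | template-bound β-truxinate (aryls cis, carboxyls cis, neighbours trans) | O=C1Oc2cccc3cccc(c23)OC(=O)[C@@H]4[C@H]1[C@@H](c1ccc(OCc2ccccc2)c(OCc2ccccc2)c1)[C@H]4c1ccc(OCc2ccccc2)c(OCc2ccccc2)c1
A3 | alternative 2 | cis-2,5-bis[3,4-bis(benzyloxy)phenyl]-2,5-dihydrofuran | C1=C[C@@H](c2ccc(OCc3ccccc3)c(OCc3ccccc3)c2)O[C@H]1c1ccc(OCc2ccccc2)c(OCc2ccccc2)c1
A4 | alternative 2 | dimethyl 2,5-cis-bis[3,4-bis(benzyloxy)phenyl]oxolane-3,4-cis-dicarboxylate (esters trans to aryls) | COC(=O)[C@@H]1[C@H](C(=O)OC)[C@@H](c2ccc(OCc3ccccc3)c(OCc3ccccc3)c2)O[C@H]1c1ccc(OCc2ccccc2)c(OCc2ccccc2)c1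
A5 | alternative 3 | methyl 6-[3,4-bis(benzyloxy)phenyl]-2-oxo-3-oxabicyclo[3.1.0]hexane-1-carboxylate, aryl trans to the lactone methylene (racemate) | COC(=O)[C@@]12C(=O)OC[C@@H]1[C@H]2c1ccc(OCc2ccccc2)c(OCc2ccccc2)c1
A6 | alternative 3 | methyl 6-[3,4-bis(benzyloxy)phenyl]-2-oxo-3-oxabicyclo[3.1.0]hexane-1-carboxylate, aryl cis to the lactone methylene (racemate) | COC(=O)[C@@]12C(=O)OC[C@@H]1[C@@H]2c1ccc(OCc2ccccc2)c(OCc2ccccc2)c1
A7 | alternative 3 | methyl 4,6-bis[3,4-bis(benzyloxy)phenyl]-3-oxotetrahydro-1H-furo[3,4-c]furan-3a(3H)-carboxylate (ester on the ring-fusion carbon next to the lactone carbonyl; aryls cis, trans to the lactone) | C3[C@@H]1[C@](C(=O)OC)(C(=O)O3)[C@@H](c2ccc(OCc3ccccc3)c(OCc3ccccc3)c2)O[C@H]1c1ccc(OCc2ccccc2)c(OCc2ccccc2)c1
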